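The constants are assumed; no experiment stands behind them.

The constants came first when you asked for a quick number and suspected that dosing L on Monday's would beat the other set-ups:

    L ⇌ Q (K1 = 0.43, k1 = 0.12 s⁻¹)
    Q ⇌ X (K2 = 0.081, k2 = 0.18 s⁻¹)
    X ⇌ L (k3 = 0.036 s⁻¹)
    L + Z → L.Z (k4 = 22 M⁻¹ s⁻¹)
    L + Q ⇌ L.Q, settled at all times (K5 = 83 M⁻¹)

| setting | Tuesday's | Thursday's | Wednesday's | Monday's |
|---|---|---|---|---|
| L | 14 mM | 14 mM | 14 mM | 14 mM (fed, over 10.0 s) |
| Z | 2.80 mM | 2.80 mM | 2.80 mM | 2.80 mM |
| time | 10 s | 10 s |  | 10 s |
| remark | everything together in a closed stirred flask, run for 10 s | plug flow through a tube for 10 s, no back-mixing | one stirred flow tank at steady state, fed with the mixture as stated, mean residence time 10 s | a stirred flask in which L is dosed at a steady rate over 10.0 s without added volume, worked up at 10 s |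

1. the set-up with the highest share of Q in all that became Q or X, at the outlet or at the end ("none" if the first two lie within 2 percentage points) (Tuesday's / Thursday's / Wednesday's / Monday's / none)
2. share of Q in all that became Q or X, at the outlet or at the end, Tuesday's
3. share of Q in all that became Q or X, at the outlet or at the end, Thursday's
4. share of Q in all that became Q or X, at the outlet or at the end, Wednesday's
5. share of Q in all that became Q or X, at the outlet or at the end, Monday's

- percentages count the L that a species holds: one L.Q counts as two
- Q is meant together with its L.Q
- the stated concentrations are those of everything mixed, before any reaction; amounts are the same in each set-up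
- the feed brings no volume worth counting
- in an amount of Q, one L.Q counts as one Q
- run time (Tuesday's): 10 s

I began with X, which did not stay long. Free Q turned into X at 0.18 s⁻¹, but X went back to Q at 2.22 s⁻¹, far faster than it went on to L at 0.036 s⁻¹. Its half-life by that way back was 0.312 s, short beside the 10 s run. So I treated X and free Q as a fast balance, a pre-equilibrium, with X equal to E times free Q, where E is 0.081. L.Q was also kept at balance: bound Q was B[L] times free Q, where B is 83 M⁻¹ and [L] is free L.

That gave me the Q share, S = (1 + B[L]) / (1 + B[L] + E), the part of Q and X that stays Q at a given free L. I guessed free L at half the charge, so S was 95.1%. Free L at the full charge gave 96.4%, a gap of 1.3 percentage points, smaller than the margin of 2 points. I therefore expected no clear winner, provided that free L ended between those two values in each set-up.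

The forecast gave 95% for Tuesday's, 95% for Thursday's, 95.5% for Wednesday's and 95.4% for Monday's, with the verdict none, and said “these values come from a rough mental integration, not an exact solution”.

The simulation gave 94.9%, 94.9%, 95.4% and 95.5% in that order, with the verdict none. Monday's stood 0.60 points above Tuesday's, less than the margin. Free L at the end of Tuesday's was 44.1% of the charge, lower than I had guessed, and S at that value is 94.9%. The neighbour of Monday's with 7.0 mM of Z ended with free L at 46.6% of the charge, where S is 95.0%, and that flask gave 95.2%.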